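**Retrosynthetic overview**
- Rings A and B are bought intact as 3′,4′-dimethoxyacetophenone 1 and 2,3,4-trimethoxybenzaldehyde 2; only the γ-pyranone ring is built, and it is formed last.
- C–C disconnection at the future C2–C3 unit: chalcone 3 ⇒ 1 + 2 (Claisen–Schmidt).
- Key C–O disconnections: the ring oxygen O1 is removed from both its bonds (O1–C8a aryl C–O and O1–C2), leading back to 3, which carries only a C–H at the future C8a.
- Forward order in one pot: directed C–H oxygenation of 3 (aryl trifluoroacetate 4, then phenol 5), 6-endo oxa-Michael closure (flavanone 6), dehydrogenation to flavone 7 (target).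

Assumption: the target is achiral (no stereocentre), so no enantiocontrol is needed; C2 of intermediate 6 is racemic and is erased in the same step. The route has only two steps, so the risk ranking at the end covers both rather than three.

**Step 1**
Reactants: 1 3′,4′-dimethoxyacetophenone; 2 2,3,4-trimethoxybenzaldehyde
Product: 3 (E)-1-(3,4-dimethoxyphenyl)-3-(2,3,4-trimethoxyphenyl)prop-2-en-1-one
Conditions: KOH (0.5 equiv, 40% aq.), EtOH, 0 °C → rt, 16 h
Reagents that add atoms: none
Why: Claisen–Schmidt (crossed aldol) condensation, in which only 1 can enolise and 2 is the only aldehyde, so E1cB dehydration of the aldol gives the conjugated (E)-enone; no stereocentre is formed.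

**Step 2**
Reactants: 3 (E)-1-(3,4-dimethoxyphenyl)-3-(2,3,4-trimethoxyphenyl)prop-2-en-1-one
Product: 7 6,7-dimethoxy-2-(2,3,4-trimethoxyphenyl)-4H-chromen-4-one, via aryl trifluoroacetate 4 (not isolated), via 2′-hydroxychalcone 5 (not isolated), via flavanone 6 (not isolated)
Conditions: Pd(TFA)2 (10 mol%), K2S2O8 (1.3 equiv), TFA/TFAA 9:1, 0.1 M, 50 °C; then H2O (20 equiv), AcOH, DMSO (20 mol%), O2 (1 atm), 80 °C; one pot
Reagents that add atoms: trifluoroacetic acid, OC(=O)C(F)(F)F
Why: Proposed new method: a tandem ketone-directed C–H oxygenation/oxidative oxa-annulation that inserts one oxygen between the ortho C–H of ring A and C-β of a plain chalcone. The enone carbonyl directs electrophilic palladation to the less hindered ortho C–H, which is para to the 3-OMe and is the innately most nucleophilic site of the ring. Persulfate oxidises the five-membered palladacycle to Pd(IV), and C–O reductive elimination gives aryl trifluoroacetate 4; TFAA keeps it masked, so the oxidisable p-methoxyphenol never meets persulfate. Added water unmasks phenol 5, which closes in acid by 6-endo oxa-Michael addition to racemic flavanone 6. The same Pd(II) then dehydrogenates 6 (Pd enolate, β-H elimination, O2 turnover) to the achiral flavone. Closest known reaction types: Pd(II)/Pd(IV) ketone-directed ortho-C–H hydroxylation of simple aryl ketones in TFA/TFAA, and Pd(II)/DMSO/O2 dehydrogenation of flavanones; to my knowledge they have not been merged or applied to chalcones.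

**Compound list**
1 | 3′,4′-dimethoxyacetophenone (acetoveratrone) | CC(=O)c1ccc(OC)c(OC)c1 | starting material
2 | 2,3,4-trimethoxybenzaldehyde | COc1ccc(C=O)c(OC)c1OC | starting material
3 | (E)-1-(3,4-dimethoxyphenyl)-3-(2,3,4-trimethoxyphenyl)prop-2-en-1-one | COc1ccc(C(=O)/C=C/c2ccc(OC)c(OC)c2OC)cc1OC | intermediate
4 | 4,5-dimethoxy-2-[(E)-3-(2,3,4-trimethoxyphenyl)prop-2-enoyl]phenyl trifluoroacetate | COc1cc(OC(=O)C(F)(F)F)c(C(=O)/C=C/c2ccc(OC)c(OC)c2OC)cc1OC | intermediate
5 | (E)-1-(2-hydroxy-4,5-dimethoxyphenyl)-3-(2,3,4-trimethoxyphenyl)prop-2-en-1-one | COc1cc(O)c(C(=O)/C=C/c2ccc(OC)c(OC)c2OC)cc1OC | intermediate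
6 | rac-6,7-dimethoxy-2-(2,3,4-trimethoxyphenyl)-2,3-dihydro-4H-chromen-4-one (racemic) | COc1cc2OC(c3ccc(OC)c(OC)c3OC)CC(=O)c2cc1OC | intermediate
7 | 6,7-dimethoxy-2-(2,3,4-trimethoxyphenyl)-4H-chromen-4-one | COc1cc2oc(-c3ccc(OC)c(OC)c3OC)cc(=O)c2cc1OC | target

**Total step count:** 2
**Longest linear sequence:** 2

**Steps most likely to fail (both steps of the route, most risky first)**

1. Step 2 (proposed new step). The risks are:
   - undirected palladation or oxidation of the electron-rich ring B (C5′);
   - over-oxidation of the unmasked p-methoxyphenol 5 to a quinone if persulfate is left when water is added;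
   - a stall at flavanone 6 in the strongly acidic medium.

   Fallback (known chemistry, pre-oxygenated ring A instead of C–H oxygenation): it sets out from 2. Aldehyde 2 is condensed with bought 1-(2-hydroxy-4,5-dimethoxyphenyl)ethanone F1 (KOH, EtOH, rt, Claisen–Schmidt) to give 5, here isolated as a solid. Compound 5 is then cyclised and dehydrogenated with I2 (10 mol%) in DMSO at 130 °C, the classical oxidative cyclisation of 2′-hydroxychalcones. The fallback comes back to the route at 7.

2. Step 1. The risks are slow condensation of the electron-rich, ortho-substituted aldehyde and Michael addition of the enolate of 1 to product 3 (1,5-diketone) on long exposure to base.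

   Fallback (olefination instead of aldol condensation, base-free in the C=C forming event): it sets out from 1. Ketone 1 is α-brominated (CuBr2, EtOAc/CHCl3, reflux) to 2-bromo-1-(3,4-dimethoxyphenyl)ethanone F2. Triphenylphosphine in toluene converts this into [2-(3,4-dimethoxyphenyl)-2-oxoethyl]triphenylphosphonium bromide F3. Aqueous NaOH/CH2Cl2 gives the stabilised ylide 1-(3,4-dimethoxyphenyl)-2-(triphenyl-λ5-phosphanylidene)ethanone F4. Wittig reaction of F4 with 2 (toluene, 110 °C) gives the (E)-enone, and the fallback comes back to the route at 3.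

**Further compounds**
F1 | step 2 | 1-(2-hydroxy-4,5-dimethoxyphenyl)ethanone (bought) | CC(=O)c1cc(OC)c(OC)cc1O
F2 | step 1 | 2-bromo-1-(3,4-dimethoxyphenyl)ethanone | COc1ccc(C(=O)CBr)cc1OC
F3 | step 1 | [2-(3,4-dimethoxyphenyl)-2-oxoethyl]triphenylphosphonium bromide | COc1ccc(C(=O)C[P+](c2ccccc2)(c2ccccc2)c2ccccc2)cc1OC.[Br-]
F4 | step 1 | 1-(3,4-dimethoxyphenyl)-2-(triphenyl-λ5-phosphanylidene)ethanone | COc1ccc(C(=O)C=P(c2ccccc2)(c2ccccc2)c2ccccc2)cc1OC
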